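- Read at 8.00 min, the winter flask holds Q at 18.7% of the X charged, a gain of 1.7 percentage points in the last 4.00 min. The summer flask, read at 20.0 min, holds 15.7% and gained 3.2 points in its last 5.00 min.

| flask | X | E | temperature | remark | time |
|---|---|---|---|---|---|
| summer | 0.15 M | 1 equiv | 65 °C | run made earlier |  |
| winter | 0.28 M | 1 equiv | 90 °C | run made earlier |  |
| south-west | 0.20 M | 1.00 equiv | 70 °C |  | 25 min |
| north-east | 0.12 M | 1.00 equiv | 110 °C |  | 25 min |

| summer: time / min | summer: Q / % | winter: time / min | winter: Q / % |
|---|---|---|---|
| 4.00 | 3.5 | 0.500 | 2.4 |
| 8.00 | 6.9 | 1.33 | 8.3 |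
| 10.0 | 8.4 | 3.00 | 14.8 |
| 15.0 | 12.5 | 4.00 | 17.0 |
| 20.0 | 15.7 | 8.00 | 18.7 |

(each reading ± 0.5 percentage points)

- which of the two ends with the higher amount of Q, in percent of the X charged ("neither" if they lie within 2 percentage points) (south-west / north-east / neither)
- Q at the end, in percent of the X charged, south-west
- Q at the end, in percent of the X charged, north-east

- where the amount of X changes, what is given in equivalents or mol% on it follows

- Q is a bis adduct, so each Q carries two E, and E is the limiting reagent for Q: as a fraction of the X charged, Q can reach half of the E charged.
- A share of the charge loses its dependence on time once a run has finished, and it is then the rate of E into Q divided by the rate of E use, summed over the run. Winter's last reading, taken as that end, gives 37.4% for the E share, twice Q divided by the equivalents of E.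
- For north-east, this reckoning supposes that Q needs a meeting of two partners while its competitor is first-order, so the share scales with concentration. Taken from winter, that gives a share of 16.0% and Q of 8.01%, with the heat of 110 °C left uncounted.
- For south-west, the summer flask's last gain, carried on to 25 min, gives 18.9%. South-west is warmer and more concentrated than summer, so this reckoning takes that figure as its floor and puts south-west ahead of north-east.
- The forecast also says south-west, with 29% for south-west and 4% for north-east, the latter lower than this reckoning's figure, on its view of “the loss much more temperature-sensitive”.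
- The flasks give 22.4% for south-west and 9.45% for north-east, so south-west ends higher.

    2 E → G (k = 0.00130 L mol⁻¹ s⁻¹, Ea = 88.0 kJ mol⁻¹)
    X + E → D + Z (k = 0.0100 L mol⁻¹ s⁻¹, Ea = 70.0 kJ mol⁻¹)
    D → J (k = 4.50 × 10⁻⁴ s⁻¹, Ea = 94.0 kJ mol⁻¹)
    E + D → Q + Z (k = 0.0120 L mol⁻¹ s⁻¹, Ea = 51.0 kJ mol⁻¹)
    (constants at 70 °C)

- In north-east, 0.0096% of the charged E is left at 25.0 min, and Q already stood at 9.45% at 12.5 min. The E share of north-east is 18.9%, against 16.0% reckoned, and that of south-west stands at 44.8% at 25.0 min, a share still moving, with 6.68% of its E charge and D at 21.2% of the X charged still in that flask. A further flask, like north-east but charged with 2.50 equiv of E, ends with Q at 29.3%, an E share of 23.4%.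

Readings and results stem from a simulated flask with constants of no real substance; scatter was added.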